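**Retrosynthetic overview**
- The target comes from methanolysis of a tricyclic lactone. Its temporary ring C (O7–C(=O)–CH2–CH(Pr)–C8) is made by a chiral-carbene annulation of hex-2-ynal onto 7-OH/C8 of the 6-prenylchromanone, which sets the side-chain R centre.
- The C6 prenyl group comes from cross-metathesis of a 6-allyl group. That allyl is delivered by a Claisen shift from O5, where C6 is the only free ortho carbon. The more reactive 7-OH is silylated meanwhile.
- Feature: in pyranone ring B, the C4 carbonyl carbon sits on ring A. Its neighbour C3 is a methine bearing CH3 and lies next to the O1-bound C2. C4 therefore maps onto an aryl aldehyde carbon, C3 with its methyl onto a vinyl group, and C2 onto the carbinol carbon of enantiopure but-3-en-2-ol. The C3–C4 bond is cut as a carbene-catalysed alkene hydroacylation.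
- The hydroacylation precursor comes from Mitsunobu inversion of (R)-but-3-en-2-ol with 2-hydroxy-4,6-dimethoxybenzaldehyde.
- Ring order: ring A is bought, ring B forms in step 2, and ring C forms in step 10 and is opened in step 11.

Key step: step 2

The sense of induction of the aminoindanol-derived triazolium salt in step 10 is not assigned in advance. Both antipodes are commercial, and a pilot run shows which one gives the 10R lactone.

**Step 1**
Reactants: 1 2-hydroxy-4,6-dimethoxybenzaldehyde; 2 (R)-but-3-en-2-ol
Product: 3 (S)-2-(but-3-en-2-yloxy)-4,6-dimethoxybenzaldehyde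
Conditions: PPh3, DIAD, THF, 0 °C → rt
Reagents that add atoms: none
Why: Mitsunobu etherification, in which the acidic salicylaldehyde phenol displaces the oxyphosphonium of 2 in an SN2 sense and inverts the R carbinol carbon to the S ether carbon that becomes C2; low temperature should keep SN2' leakage to the separable linear crotyl ether minor.

**Step 2**
Reactants: 3 (S)-2-(but-3-en-2-yloxy)-4,6-dimethoxybenzaldehyde
Product: 5 (2S,3S)-5,7-dimethoxy-2,3-dimethylchroman-4-one, via (2S,3R)-cis-chromanone 4 (not isolated)
Conditions: 2-mesityl-6,7-dihydro-5H-pyrrolo[2,1-c][1,2,4]triazol-2-ium chloride (20 mol %), DBU (20 mol %), degassed 1,4-dioxane (0.1 M), 90 °C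
Reagents that add atoms: none
Why: The carbene released by DBU adds to the aldehyde and proton transfer gives the enaminol, an acyl anion equivalent, whose O–H and nucleophilic carbon add across the tethered vinyl group through one concerted, asynchronous, ene-like five-centre transition state that makes C3–C4 while the hydrogen lands on the terminal carbon (the future C3 methyl); loss of the carbene from the resulting alkoxide gives the ketone. The closest known reaction is the carbene-catalysed intramolecular hydroacylation of unactivated alkenes in 2-allyloxybenzaldehydes to 3-methylchroman-4-ones, to which 3 adds only a methyl on the ether carbon and a second ortho oxygen. Ring B closes 6-exo-trig on the internal alkene carbon, since only this mode lets the hydroxyl hydrogen reach the other alkene carbon within the five-centre array. C2 takes no part and keeps the S configuration from step 1, whereas C3 forms with little facial bias and, being alpha to the ketone, is equilibrated by the amidine so that cis epimer 4 drains toward the diequatorial trans isomer 5; this preference is only moderate, so remaining 4 is separated and recycled with Et3N. The step needs hydroacylation to outrun benzoin coupling, aryl ether Claisen shift and retro-oxa-Michael opening of the product: the two ortho oxygens crowd the aldehyde too much for benzoin coupling, 90 °C lies well below the Claisen threshold of such ethers, and DBU is held equimolar to the azolium salt so that hardly any free base remains to open ring B and erode C2.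

**Step 3**
Reactants: 5 (2S,3S)-5,7-dimethoxy-2,3-dimethylchroman-4-one
Product: 6 (2S,3S)-5,7-dihydroxy-2,3-dimethylchroman-4-one
Conditions: BBr3 (5 equiv), CH2Cl2, −78 °C → rt; ice-water
Reagents that add atoms: none
Why: Lewis-acid aryl methyl ether cleavage, in which bromide attacks the unhindered methyl carbons (the peri 5-OMe first, through the O4/O5 boron chelate), whereas breaking O1–C2 would need displacement at a branched secondary carbon beta to a complexed carbonyl, so ring B and both stereocentres should persist.

**Step 4**
Reactants: 6 (2S,3S)-5,7-dihydroxy-2,3-dimethylchroman-4-one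
Product: 7 (2S,3S)-7-[(tert-butyldimethylsilyl)oxy]-5-hydroxy-2,3-dimethylchroman-4-one
Conditions: TBSCl (1.05 equiv), imidazole, DMF, 0 °C
Reagents that add atoms: tert-butyldimethylsilyl chloride, CC(C)(C)[Si](C)(C)Cl
Why: Chemoselective silylation, since 7-OH is the free and more acidic phenol while 5-OH is tied up in a hydrogen bond to C4=O; the mask is needed because any direct alkylation of 6 would occur at O7 rather than O5.

**Step 5**
Reactants: 7 (2S,3S)-7-[(tert-butyldimethylsilyl)oxy]-5-hydroxy-2,3-dimethylchroman-4-one; 8 prop-2-en-1-ol (allyl alcohol)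
Product: 9 (2S,3S)-5-(allyloxy)-7-[(tert-butyldimethylsilyl)oxy]-2,3-dimethylchroman-4-one
Conditions: PPh3, DIAD, THF, 0 °C → rt
Reagents that add atoms: none
Why: Mitsunobu etherification alkylates even the hydrogen-bonded 5-OH with a primary allylic alcohol under essentially neutral conditions, so no carbonate or amidine base is present that could enolise C3, open ring B or strip the aryl silyl ether.

**Step 6**
Reactants: 9 (2S,3S)-5-(allyloxy)-7-[(tert-butyldimethylsilyl)oxy]-2,3-dimethylchroman-4-one
Product: 10 (2S,3S)-6-allyl-7-[(tert-butyldimethylsilyl)oxy]-5-hydroxy-2,3-dimethylchroman-4-one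
Conditions: Eu(fod)3 (fod = 6,6,7,7,8,8,8-heptafluoro-2,2-dimethyloctane-3,5-dionate; 10 mol %), PhCl, 120 °C
Reagents that add atoms: none
Why: Aromatic Claisen rearrangement, in which the [3,3] shift from O5 can end productively only at C6 because the other ortho carbon, C4a, is quaternary; tautomerisation of the C6 dienone restores the chelated 5-OH, and binding of trivalent europium to the O4/O5 pair lowers the temperature needed, which spares C2 and the silyl ether.

**Step 7**
Reactants: 10 (2S,3S)-6-allyl-7-[(tert-butyldimethylsilyl)oxy]-5-hydroxy-2,3-dimethylchroman-4-one; 11 2-methylbut-2-ene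
Product: 12 (2S,3S)-7-[(tert-butyldimethylsilyl)oxy]-5-hydroxy-2,3-dimethyl-6-(3-methylbut-2-en-1-yl)chroman-4-one
Conditions: second-generation Grubbs catalyst, (H2IMes)(PCy3)Cl2Ru=CHPh (5 mol %), 2-methylbut-2-ene/CH2Cl2, sealed tube, 40 °C
Reagents that add atoms: none
Why: Olefin cross-metathesis of a terminal allyl arene with excess 2-methylbut-2-ene is the standard conversion of allyl into prenyl; propene escapes and the trisubstituted product alkene does not re-enter the catalytic cycle.

**Step 8**
Reactants: 12 (2S,3S)-7-[(tert-butyldimethylsilyl)oxy]-5-hydroxy-2,3-dimethyl-6-(3-methylbut-2-en-1-yl)chroman-4-one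
Product: 13 (2S,3S)-5,7-dihydroxy-2,3-dimethyl-6-(3-methylbut-2-en-1-yl)chroman-4-one
Conditions: TBAF, AcOH (1:1), THF, 0 °C
Reagents that add atoms: none
Why: Fluoride-induced cleavage of an aryl silyl ether, buffered with acetic acid so that nothing basic acts on C3 or ring B, and free of the strong acid that could cyclise the prenyl group onto a flanking phenol.

**Step 9**
Reactants: 14 hex-2-yn-1-ol
Product: 15 hex-2-ynal
Conditions: activated MnO2 (excess), CH2Cl2, rt
Reagents that add atoms: none
Why: Manganese dioxide oxidation of a propargylic alcohol stops at the ynal, which is used promptly as a solution because it is volatile and prone to oligomerise.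

**Step 10**
Reactants: 13 (2S,3S)-5,7-dihydroxy-2,3-dimethyl-6-(3-methylbut-2-en-1-yl)chroman-4-one; 15 hex-2-ynal
Product: 16 (2S,3S,10R)-5-hydroxy-2,3-dimethyl-6-(3-methylbut-2-en-1-yl)-10-propyl-2,3,9,10-tetrahydro-4H,8H-pyrano[2,3-f]chromene-4,8-dione
Conditions: cis-2-mesityl-5a,10b-dihydro-4H,6H-indeno[2,1-b][1,2,4]triazolo[4,3-d][1,4]oxazin-2-ium chloride (10 mol %; the enantiomer that gives the 10R lactone), no added base, toluene, 40 °C, slow addition of 15 (1.5 equiv)
Reagents that add atoms: none
Why: Proposed new method: the carbene turns ynal 15 by internal redox into the (E)-hex-2-enoyl azolium; the 7-OH, a vinylogous acid through C4=O with an acidity close to that of the stable enols known to react, adds to the acyl carbon, and a [3,3] shift of the hemiketal (or the equivalent Michael addition of the phenoxide) joins the beta carbon to C8, the only unsubstituted ring carbon, after which O7 acylation closes ring C 6-exo-trig and frees the carbene; plain O-acylation should be reversible because the aryl ester of so acidic a phenol is re-activated by the carbene, the indane wall of the catalyst shields one face of the enoyl azolium and sets 10R independently of the remote C2/C3 centres, and the closest known reaction type is the carbene-catalysed annulation of ynals with kojic acids, 1,3-dicarbonyl compounds and 2-naphthols to dihydropyranones.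

**Step 11**
Reactants: 16 (2S,3S,10R)-5-hydroxy-2,3-dimethyl-6-(3-methylbut-2-en-1-yl)-10-propyl-2,3,9,10-tetrahydro-4H,8H-pyrano[2,3-f]chromene-4,8-dione
Product: 17 methyl (3R)-3-[(2S,3S)-5,7-dihydroxy-2,3-dimethyl-6-(3-methylbut-2-en-1-yl)-4-oxochroman-8-yl]hexanoate (CNP0068017.2)
Conditions: MeOH, DMAP (10 mol %), 0 °C → rt; neutral work-up
Reagents that add atoms: methanol, CO
Why: Nucleophile-catalysed transesterification, since the lactone is the aryl ester of an acidic phenol and is opened readily by methanol; the large excess of methanol holds the equilibrium on the hydroxy ester side, and the conditions are too mild to disturb C2, C3 or the non-acidic benzylic centre.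

**Compound list**
1 | 2-hydroxy-4,6-dimethoxybenzaldehyde | COc1cc(O)c(C=O)c(OC)c1 | starting material
2 | (R)-but-3-en-2-ol | C[C@@H](O)C=C | starting material
3 | (S)-2-(but-3-en-2-yloxy)-4,6-dimethoxybenzaldehyde | COc1cc(OC)c(C=O)c(O[C@@H](C)C=C)c1 | intermediate
4 | (2S,3R)-5,7-dimethoxy-2,3-dimethylchroman-4-one (cis epimer, not isolated) | COc1cc(OC)c2c(c1)O[C@@H](C)[C@@H](C)C2=O | intermediate
5 | (2S,3S)-5,7-dimethoxy-2,3-dimethylchroman-4-one | COc1cc(OC)c2c(c1)O[C@@H](C)[C@H](C)C2=O | intermediate
6 | (2S,3S)-5,7-dihydroxy-2,3-dimethylchroman-4-one | Oc1cc(O)c2c(c1)O[C@@H](C)[C@H](C)C2=O | intermediate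
7 | (2S,3S)-7-[(tert-butyldimethylsilyl)oxy]-5-hydroxy-2,3-dimethylchroman-4-one | CC(C)(C)[Si](C)(C)Oc1cc(O)c2c(c1)O[C@@H](C)[C@H](C)C2=O | intermediate
8 | prop-2-en-1-ol (allyl alcohol) | C=CCO | starting material
9 | (2S,3S)-5-(allyloxy)-7-[(tert-butyldimethylsilyl)oxy]-2,3-dimethylchroman-4-one | CC(C)(C)[Si](C)(C)Oc1cc(OCC=C)c2c(c1)O[C@@H](C)[C@H](C)C2=O | intermediate
10 | (2S,3S)-6-allyl-7-[(tert-butyldimethylsilyl)oxy]-5-hydroxy-2,3-dimethylchroman-4-one | CC(C)(C)[Si](C)(C)Oc1c(CC=C)c(O)c2c(c1)O[C@@H](C)[C@H](C)C2=O | intermediate
11 | 2-methylbut-2-ene | CC=C(C)C | starting material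
12 | (2S,3S)-7-[(tert-butyldimethylsilyl)oxy]-5-hydroxy-2,3-dimethyl-6-(3-methylbut-2-en-1-yl)chroman-4-one | CC(C)(C)[Si](C)(C)Oc1c(CC=C(C)C)c(O)c2c(c1)O[C@@H](C)[C@H](C)C2=O | intermediate
13 | (2S,3S)-5,7-dihydroxy-2,3-dimethyl-6-(3-methylbut-2-en-1-yl)chroman-4-one | Oc1c(CC=C(C)C)c(O)c2c(c1)O[C@@H](C)[C@H](C)C2=O | intermediate
14 | hex-2-yn-1-ol | CCCC#CCO | starting material
15 | hex-2-ynal | CCCC#CC=O | intermediate
16 | (2S,3S,10R)-5-hydroxy-2,3-dimethyl-6-(3-methylbut-2-en-1-yl)-10-propyl-2,3,9,10-tetrahydro-4H,8H-pyrano[2,3-f]chromene-4,8-dione | CCC[C@@H]1CC(=O)Oc2c1c3O[C@@H](C)[C@H](C)C(=O)c3c(O)c2CC=C(C)C | intermediate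
17 | methyl (3R)-3-[(2S,3S)-5,7-dihydroxy-2,3-dimethyl-6-(3-methylbut-2-en-1-yl)-4-oxochroman-8-yl]hexanoate | CCC[C@H](CC(=O)OC)c1c(O)c(CC=C(C)C)c(O)c2c1O[C@@H](C)[C@H](C)C2=O | target

**Total step count:** 11
**Longest linear sequence:** 10 (steps 1–8, 10 and 11; step 9 is a one-step side branch)

**Steps most likely to fail**

1. **Step 10 (bears the label).**
   - The phenol may be acylated on oxygen and stall at the hexenoate ester stage.
   - C8 of the acyl-deactivated ring may be too weak a carbon nucleophile.
   - Facial discrimination with a slim n-propyl group may be poor.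
   - The fallback sets out from 13 and returns at 16. It gives up catalyst control in favour of known Michael chemistry plus separation.
   - Butanal and Meldrum's acid are condensed in the presence of 13 (proline cat., MeCN, rt). This forms 5-butylidene-2,2-dimethyl-1,3-dioxane-4,6-dione F1 in the flask.
   - C8 of the phenoxide adds to F1 in a Michael sense, as acylphloroglucinols are known to do with alkylidene 1,3-dicarbonyl acceptors. This gives the Meldrum's acid adduct F2 as both epimers at the benzylic carbon.
   - Heating in toluene–pyridine lets 7-OH open the dioxanedione with loss of acetone and carbon dioxide. This gives 16 together with the 10S-epimeric lactone F3.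
   - Because ring B is already enantiopure, 16 and F3 are diastereomers and are parted by chromatography or crystallisation.

2. **Step 2 (key step).**
   - Carbene addition to the doubly ortho-oxygenated, electron-rich aldehyde may be too slow.
   - Prolonged heating with base may open the product by retro-oxa-Michael reaction and erode C2.
   - The ether may begin to undergo a Claisen shift.
   - The fallback sets out from 3 and returns at 5. It makes the same C3–C4 bond in the radical manifold under neutral conditions.
   - Pinnick oxidation (NaClO2, NaH2PO4, 2-methylbut-2-ene, t-BuOH/H2O) gives (S)-2-(but-3-en-2-yloxy)-4,6-dimethoxybenzoic acid F4.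
   - (PhSe)2/Bu3P converts it into Se-phenyl (S)-2-(but-3-en-2-yloxy)-4,6-dimethoxybenzoselenoate F5.
   - (Me3Si)3SiH with Et3B/air in toluene at rt generates the aroyl radical. It cyclises 6-exo-trig onto the internal alkene carbon, and the primary radical is reduced to the C3 methyl.
   - The resulting mixture of 4 and 5 is equilibrated with Et3N at rt, and 5 is isolated.

3. **Step 3.**
   - Boron- or HBr-promoted enolisation may be followed by opening and reclosure of ring B, with loss of C2 integrity.
   - Cleavage of the deactivated 7-OMe may be incomplete.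
   - The fallback sets out from 2 and returns at 6. It replaces the methyl ethers by acetal groups so that no strong Lewis acid is needed.
   - Commercial 2,4,6-trihydroxybenzaldehyde is bis-protected (MOMCl, i-Pr2NEt, CH2Cl2, 0 °C) to 2-hydroxy-4,6-bis(methoxymethoxy)benzaldehyde F6.
   - Mitsunobu reaction with 2 gives (S)-2-(but-3-en-2-yloxy)-4,6-bis(methoxymethoxy)benzaldehyde F7.
   - The carbene hydroacylation of step 2 gives (2S,3S)-5,7-bis(methoxymethoxy)-2,3-dimethylchroman-4-one F8.
   - Dilute HCl in MeOH at rt to 40 °C releases 6.

**Further compounds**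
F1 | step 10 | 5-butylidene-2,2-dimethyl-1,3-dioxane-4,6-dione | CCCC=C1C(=O)OC(C)(C)OC1=O
F2 | step 10 | 5-{1-[(2S,3S)-5,7-dihydroxy-2,3-dimethyl-6-(3-methylbut-2-en-1-yl)-4-oxochroman-8-yl]butyl}-2,2-dimethyl-1,3-dioxane-4,6-dione (both epimers at the benzylic carbon) | CCCC(C1C(=O)OC(C)(C)OC1=O)c1c(O)c(CC=C(C)C)c(O)c2c1O[C@@H](C)[C@H](C)C2=O
F3 | step 10 | (2S,3S,10S)-5-hydroxy-2,3-dimethyl-6-(3-methylbut-2-en-1-yl)-10-propyl-2,3,9,10-tetrahydro-4H,8H-pyrano[2,3-f]chromene-4,8-dione | CCC[C@H]1CC(=O)Oc2c1c3O[C@@H](C)[C@H](C)C(=O)c3c(O)c2CC=C(C)C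
F4 | step 2 | (S)-2-(but-3-en-2-yloxy)-4,6-dimethoxybenzoic acid | COc1cc(OC)c(C(=O)O)c(O[C@@H](C)C=C)c1
F5 | step 2 | Se-phenyl (S)-2-(but-3-en-2-yloxy)-4,6-dimethoxybenzoselenoate | COc1cc(OC)c(C(=O)[Se]c2ccccc2)c(O[C@@H](C)C=C)c1
F6 | step 3 | 2-hydroxy-4,6-bis(methoxymethoxy)benzaldehyde | COCOc1cc(O)c(C=O)c(OCOC)c1
F7 | step 3 | (S)-2-(but-3-en-2-yloxy)-4,6-bis(methoxymethoxy)benzaldehyde | COCOc1cc(OCOC)c(C=O)c(O[C@@H](C)C=C)c1
F8 | step 3 | (2S,3S)-5,7-bis(methoxymethoxy)-2,3-dimethylchroman-4-one | COCOc1cc(OCOC)c2c(c1)O[C@@H](C)[C@H](C)C2=O
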